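**Retrosynthetic overview**

1. Target 16 ⇐ α-face epoxidation of the C8=C9 alkene of ester 15 ⇐ acylation of the C6–OH of diol 12 with 4-acetoxybenzoyl chloride 13.
2. Diol 12 ⇐ chelation-controlled reduction of ketol 11.
3. Ketol 11 ⇐ enantioselective [3+2] annulation of dienone 6 with cyclopropanol 8 (zinc homoenolate conjugate addition, then aldol): the five-membered ring is formed second.
4. Dienone 6 ⇐ dearomative one-carbon ring expansion of 2,5-dimethylphenol 1 (Birch reduction of its silyl ether, cyclopropanation, oxidative ring opening): the seven-membered ring is formed first, and the arene supplies C1, C6–C10, both methyl groups, the C6 oxygen and the C8=C9 double bond.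
5. Ring order: seven-membered carbocycle, then cyclopentane, then oxirane.

Assumption and numbering: the configuration is taken exactly as written in the SMILES; with C1 = ring-fusion C(CH3), C2/C3 = CH2, C4 = C(OH)(iPr), C5 = ring-fusion CH, C6 = CH–O(ester), C7 = CH2, C8 = C(CH3), C9 = CH, C10 = CH2, this is 1R,4R,5S,6R,8R,9S (trans ring fusion; 1-CH3, 4-OH and 6-O on one face, called β; H-5 and the epoxide oxygen on the other face, α).

**Step 1**
Reactants: 1 2,5-dimethylphenol
Product: 2 tert-butyl(2,5-dimethylphenoxy)dimethylsilane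
Conditions: TBSCl, imidazole, DMF, 22 °C
Reagents that add atoms: tert-butyldimethylsilyl chloride, CC(C)(C)[Si](C)(C)Cl
Why: Imidazole-assisted silylation of the phenol, chosen because an aryl silyl ether survives dissolving-metal reduction and then gives a silyl enol ether directly; no stereocentre is formed.

**Step 2**
Reactants: 2 tert-butyl(2,5-dimethylphenoxy)dimethylsilane
Product: 3 tert-butyl[(2,5-dimethylcyclohexa-1,4-dien-1-yl)oxy]dimethylsilane
Conditions: Li, t-BuOH, NH3(l)–THF, −78 → −33 °C
Reagents that add atoms: none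
Why: Birch reduction breaks the aromaticity by protonating the two unsubstituted para-related ring carbons (arene C3 and C6), so the oxygen and both methyl groups stay on the two isolated double bonds, giving a silyl enol ether (future C6/C1) and a trisubstituted alkene that is carried through as C8=C9; no stereocentre is formed.

**Step 3**
Reactants: 3 tert-butyl[(2,5-dimethylcyclohexa-1,4-dien-1-yl)oxy]dimethylsilane
Product: 4 tert-butyl[(3,6-dimethylbicyclo[4.1.0]hept-3-en-1-yl)oxy]dimethylsilane (racemic)
Conditions: Et2Zn (1.1 equiv), CH2I2 (1.1 equiv), CH2Cl2, 0 °C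
Reagents that add atoms: diiodomethane, ICI
Why: Furukawa–Simmons–Smith cyclopropanation, in which the electrophilic zinc carbenoid adds fastest to the electron-rich silyl enol ether double bond and delivers the CH2 that becomes C5; the two new centres are racemic and are destroyed in step 4.

**Step 4**
Reactants: 4 tert-butyl[(3,6-dimethylbicyclo[4.1.0]hept-3-en-1-yl)oxy]dimethylsilane
Product: 6 3,6-dimethylcyclohepta-2,5-dien-1-one, via chloroketone 5 (not isolated)
Conditions: FeCl3 (2.2 equiv), DMF, 0 → 22 °C; then NaOAc, MeOH, 50 °C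
Reagents that add atoms: none
Why: Ito–Saegusa oxidative ring expansion, in which one-electron oxidation by FeCl3 cleaves the internal cyclopropane bond to the tertiary radical, chlorine transfer gives β-chloro ketone 5, and acetate eliminates HCl into conjugation to give the seven-membered dienone; no stereocentre remains.

**Step 5**
Reactants: 7 methyl 2-methylpropanoate
Product: 8 1-(propan-2-yl)cyclopropan-1-ol
Conditions: EtMgBr (2.2 equiv), Ti(OiPr)4 (10 mol%), Et2O, 20 °C; then H2O
Reagents that add atoms: ethylmagnesium bromide, CC[Mg]Br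
Why: Kulinkovich cyclopropanation, in which the titanacyclopropane formed from EtMgBr and Ti(OiPr)4 adds twice to the ester carbonyl; no stereocentre is formed.

**Step 6**
Reactants: 6 3,6-dimethylcyclohepta-2,5-dien-1-one; 8 1-(propan-2-yl)cyclopropan-1-ol
Product: 11 (3R,3aR,8aR)-3-hydroxy-6,8a-dimethyl-3-(propan-2-yl)-2,3,3a,5,8,8a-hexahydroazulen-4(1H)-one, via zinc homoenolate 9 (not isolated), via zinc enolate 10 (not isolated)
Conditions: 8 (2.4 equiv), Et2Zn (1.2 equiv), THF, 0 → 22 °C; then 6, Cu(OTf)2 (5 mol%), chiral hydroxyalkyl imidazolinium hexafluorophosphate derived from leucinol (carbene precursor, 6 mol%, enantiomer chosen on the first run to give 1R), −30 → 22 °C; then 40 °C, 2 h; pH 7 buffer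
Reagents that add atoms: none
Why: Proposed new method: Et2Zn opens the cyclopropanol to the zinc homoenolate 9, a copper–carbene catalyst transfers its CH2 terminus to the β-carbon of the enone and sets the quaternary C1, and the regiodefined zinc enolate 10 closes onto the pendant isopropyl ketone under equilibrating zinc-aldolate conditions to the most stable ketol (trans ring fusion next to the seven-ring ketone, C4–O chelated to the C6 carbonyl and therefore cis to the angular methyl, isopropyl on the open α face); the closest known reaction types are the copper–N-heterocyclic-carbene-catalysed enantioselective conjugate addition of dialkylzincs to β-methyl cycloheptenones, conjugate additions of cyclopropanol-derived zinc homoenolates, and copper-catalysed conjugate addition–aldol cyclisations of zinc enolates onto ketones.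

**Step 7**
Reactants: 11 (3R,3aR,8aR)-3-hydroxy-6,8a-dimethyl-3-(propan-2-yl)-2,3,3a,5,8,8a-hexahydroazulen-4(1H)-one
Product: 12 (3R,3aS,4R,8aR)-6,8a-dimethyl-3-(propan-2-yl)-1,2,3,3a,4,5,8,8a-octahydroazulene-3,4-diol
Conditions: Et2BOMe (1.1 equiv), NaBH4, THF–MeOH 4:1, −78 °C; then H2O, MeOH co-evaporation
Reagents that add atoms: none
Why: Narasaka–Prasad syn-selective 1,3-reduction, in which Et2BOMe ties the tertiary OH and the ketone into a six-membered boron chelate and external hydride adds to C6 from the α face, away from the axial angular methyl group (as in reductions of 6-oxo steroids), giving the 6β-alcohol syn to the 4β-OH.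

**Step 8**
Reactants: 12 (3R,3aS,4R,8aR)-6,8a-dimethyl-3-(propan-2-yl)-1,2,3,3a,4,5,8,8a-octahydroazulene-3,4-diol; 13 4-(acetyloxy)benzoyl chloride
Product: 15 (3R,3aS,4R,8aR)-3-hydroxy-6,8a-dimethyl-3-(propan-2-yl)-1,2,3,3a,4,5,8,8a-octahydroazulen-4-yl 4-hydroxybenzoate, via acetoxybenzoate 14 (not isolated)
Conditions: 13 (1.3 equiv), Et3N, DMAP (cat.), CH2Cl2, 0 → 22 °C; then pyrrolidine, 0 °C, 30 min
Reagents that add atoms: none
Why: DMAP-catalysed acylation of the secondary C6 alcohol with retention (the tertiary C4 alcohol does not react), followed in the same flask by aminolysis of the far more reactive aryl acetate, which leaves the hindered benzoate untouched.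

**Step 9**
Reactants: 15 (3R,3aS,4R,8aR)-3-hydroxy-6,8a-dimethyl-3-(propan-2-yl)-1,2,3,3a,4,5,8,8a-octahydroazulen-4-yl 4-hydroxybenzoate
Product: 16 (1R,4R,5S,6R,8R,9S)-8,9-epoxy-4-hydroxydaucan-6-yl 4-hydroxybenzoate (target)
Conditions: mCPBA (1.1 equiv), CH2Cl2, 0 °C
Reagents that add atoms: 3-chloroperoxybenzoic acid, OOC(=O)c1cccc(Cl)c1
Why: Prilezhaev epoxidation of the only alkene, in which the axial angular methyl at C1 and the axial 6β-acyloxy group flank C9 and C8 on the β face of the trans-fused chair, so the peracid adds from the α face and sets C8 (R) and C9 (S).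

**Compound list**

1 | 2,5-dimethylphenol | Cc1ccc(C)c(O)c1 | starting material
2 | tert-butyl(2,5-dimethylphenoxy)dimethylsilane | Cc1ccc(C)c(O[Si](C)(C)C(C)(C)C)c1 | intermediate
3 | tert-butyl[(2,5-dimethylcyclohexa-1,4-dien-1-yl)oxy]dimethylsilane | CC1=C(O[Si](C)(C)C(C)(C)C)CC(C)=CC1 | intermediate
4 | tert-butyl[(3,6-dimethylbicyclo[4.1.0]hept-3-en-1-yl)oxy]dimethylsilane, racemic | CC1=CCC2(C)CC2(O[Si](C)(C)C(C)(C)C)C1 | intermediate
5 | 3-chloro-3,6-dimethylcyclohept-5-en-1-one, racemic | CC1=CCC(C)(Cl)CC(=O)C1 | intermediate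
6 | 3,6-dimethylcyclohepta-2,5-dien-1-one | CC1=CC(=O)CC(C)=CC1 | intermediate
7 | methyl 2-methylpropanoate (methyl isobutyrate) | COC(=O)C(C)C | starting material
8 | 1-(propan-2-yl)cyclopropan-1-ol | CC(C)C1(O)CC1 | intermediate
9 | bis(4-methyl-3-oxopentyl)zinc | CC(C)C(=O)CC[Zn]CCC(=O)C(C)C | intermediate
10 | {[(3R)-3,6-dimethyl-3-(4-methyl-3-oxopentyl)cyclohepta-1,5-dien-1-yl]oxy}(4-methyl-3-oxopentyl)zinc | CC(C)C(=O)CC[C@]1(C)CC=C(C)CC(O[Zn]CCC(=O)C(C)C)=C1 | intermediate
11 | (3R,3aR,8aR)-3-hydroxy-6,8a-dimethyl-3-(propan-2-yl)-2,3,3a,5,8,8a-hexahydroazulen-4(1H)-one | CC(C)[C@]1(O)CC[C@]2(C)CC=C(C)CC(=O)[C@H]21 | intermediate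
12 | (3R,3aS,4R,8aR)-6,8a-dimethyl-3-(propan-2-yl)-1,2,3,3a,4,5,8,8a-octahydroazulene-3,4-diol | CC(C)[C@]1(O)CC[C@]2(C)CC=C(C)C[C@@H](O)[C@H]21 | intermediate
13 | 4-(acetyloxy)benzoyl chloride | CC(=O)Oc1ccc(cc1)C(Cl)=O | starting material
14 | (3R,3aS,4R,8aR)-3-hydroxy-6,8a-dimethyl-3-(propan-2-yl)-1,2,3,3a,4,5,8,8a-octahydroazulen-4-yl 4-(acetyloxy)benzoate | CC(C)[C@]1(O)CC[C@]2(C)CC=C(C)C[C@@H](OC(=O)c3ccc(OC(C)=O)cc3)[C@H]21 | intermediate
15 | (3R,3aS,4R,8aR)-3-hydroxy-6,8a-dimethyl-3-(propan-2-yl)-1,2,3,3a,4,5,8,8a-octahydroazulen-4-yl 4-hydroxybenzoate | CC(C)[C@]1(O)CC[C@]2(C)CC=C(C)C[C@@H](OC(=O)c3ccc(O)cc3)[C@H]21 | intermediate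
16 | (1R,4R,5S,6R,8R,9S)-8,9-epoxy-4-hydroxydaucan-6-yl 4-hydroxybenzoate | CC(C)[C@]1(O)CC[C@]2(C)C[C@@H]3O[C@]3(C)C[C@@H](OC(=O)c3ccc(O)cc3)[C@H]21 | target

**Step count and risks**

Total step count: 9. Longest linear sequence: 8 (steps 1–4 and 6–9; step 5 is a one-step branch).

The three steps most likely to fail:

**Step 6.** The homoenolate may not add to the hindered β-carbon, the enantioselectivity may be low, or the aldol may stop at a different diastereomer. The fallback separates the two events and makes the quaternary centre with a Grignard reagent, for which copper–carbene catalysis on β-methyl cycloalkenones is established. It sets out from 6 and comes back at 11. Isobutyryl chloride and ethylene (AlCl3, CH2Cl2) give 1-chloro-4-methylpentan-3-one F1. Ketalisation with ethane-1,2-diol (TsOH, toluene, Dean–Stark) gives 2-(2-chloroethyl)-2-(propan-2-yl)-1,3-dioxolane F2. Its Grignard reagent (Mg, THF) is added to 6 with Cu(OTf)2 and the chiral imidazolinium salt (Et2O, −30 °C) to give (3R)-3,6-dimethyl-3-{2-[2-(propan-2-yl)-1,3-dioxolan-2-yl]ethyl}cyclohept-5-en-1-one F3. PPTS in wet acetone frees (3R)-3,6-dimethyl-3-(4-methyl-3-oxopentyl)cyclohept-5-en-1-one F4. Catalytic KOtBu in t-BuOH–THF at 0 °C then closes the aldol under equilibrating conditions to 11.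

**Step 4.** The skipped dienone 6 can slip into conjugation, and the radical ring opening of the hindered silyl ether may be sluggish. The fallback replaces the radical ring expansion by a carbene addition and electrocyclic opening; it sets out from 3 and comes back at 6. Dibromocarbene (CHBr3, KOtBu, pentane, −20 °C) adds to the silyl enol ether double bond to give tert-butyl[(7,7-dibromo-3,6-dimethylbicyclo[4.1.0]hept-3-en-1-yl)oxy]dimethylsilane F5. Warming in toluene opens the cyclopropane to the allyl cation with loss of the silyl bromide and gives 2-bromo-3,6-dimethylcyclohepta-2,5-dien-1-one F6. Radical hydrodebromination (Bu3SnH, AIBN, benzene, 80 °C) gives 6.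

**Step 9.** The peracid may attack the β face. The fallback goes through a halohydrin, which places the epoxide oxygen on the face opposite to the one the electrophile attacks; it sets out from 12 and comes back at 16. Diol 12 is acylated as in step 8 but without the pyrrolidine treatment, and acetate 14 is isolated. NBS in aqueous acetone gives the bromohydrin (3R,3aS,4R,6R,7R,8aR)-7-bromo-3,6-dihydroxy-6,8a-dimethyl-3-(propan-2-yl)decahydroazulen-4-yl 4-(acetyloxy)benzoate F7 (9β-Br, 8α-OH). K2CO3 in MeOH closes the epoxide by displacement of bromide with inversion at C9 and cleaves the aryl acetate in the same flask to give 16.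

**Further compounds**

F1 | step 6 | 1-chloro-4-methylpentan-3-one | CC(C)C(=O)CCCl
F2 | step 6 | 2-(2-chloroethyl)-2-(propan-2-yl)-1,3-dioxolane | CC(C)C1(CCCl)OCCO1
F3 | step 6 | (3R)-3,6-dimethyl-3-{2-[2-(propan-2-yl)-1,3-dioxolan-2-yl]ethyl}cyclohept-5-en-1-one | CC(C)C1(CC[C@]2(C)CC=C(C)CC(=O)C2)OCCO1
F4 | step 6 | (3R)-3,6-dimethyl-3-(4-methyl-3-oxopentyl)cyclohept-5-en-1-one | CC(C)C(=O)CC[C@]1(C)CC=C(C)CC(=O)C1
F5 | step 4 | tert-butyl[(7,7-dibromo-3,6-dimethylbicyclo[4.1.0]hept-3-en-1-yl)oxy]dimethylsilane, racemic | CC1=CCC2(C)C(Br)(Br)C2(O[Si](C)(C)C(C)(C)C)C1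
F6 | step 4 | 2-bromo-3,6-dimethylcyclohepta-2,5-dien-1-one | CC1=CCC(C)=C(Br)C(=O)C1
F7 | step 9 | (3R,3aS,4R,6R,7R,8aR)-7-bromo-3,6-dihydroxy-6,8a-dimethyl-3-(propan-2-yl)decahydroazulen-4-yl 4-(acetyloxy)benzoate | CC(C)[C@]1(O)CC[C@]2(C)C[C@@H](Br)[C@](C)(O)C[C@@H](OC(=O)c3ccc(OC(C)=O)cc3)[C@H]21
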